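**Retrosynthetic overview**
1. The ring acyloxy group (senecioate) is put on last by enolate oxygenation and in-flask acylation of the epoxy ketone. The oxirane comes from hydroxyl-directed epoxidation of a cis-carveol-type allylic alcohol.
2. The side-chain angelate comes from the free carbinol. Its C–C bond to the prenyl unit and its stereocentre come from a phosphoric-acid-catalysed linear prenylboration of a ring-bound α-substituted acrolein (the new step).
3. The cyclohexenone and its ring stereocentre come from an amine-catalysed Michael addition of tert-butyl 3-oxopentanoate to a 2,4-dienal, followed by aldol condensation and decarboxylation.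
4. The dienal comes from a Heck coupling of 2-bromoacrolein diethyl acetal with acrolein.
5. Ring order: cyclohexenone first (from acyclic, achiral material), oxirane second.

Assumption: the tertiary boronate is not taken as purchasable and is made in one step; (S)-TRIP is taken to induce Si-face attack with it as with allyl pinacolboronate (otherwise the (R)-acid is used); atom labels follow the bisabolane skeleton (C1 ring CH–O-senecioyl, C2 C=O, C3/C4 oxirane carbons, C5 CH2, C6 ring CH, C7=C14H2, C8 CH–O-angeloyl).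

**Step 1**
Reactants: 1 2-bromo-3,3-diethoxyprop-1-ene; 2 acrolein
Product: 3 (2E)-4-(diethoxymethyl)penta-2,4-dienal
Conditions: Pd(OAc)2 (5 mol%), Bu4NCl, NaHCO3, DMF, 40 °C
Reagents that add atoms: none
Why: Mizoroki–Heck vinylation under ligand-free Jeffery conditions, in which oxidative addition of the vinyl bromide, insertion into acrolein at its unsubstituted terminus and syn β-hydride elimination give the E-enal while the mild bicarbonate medium leaves the acetal and aldehyde intact; no stereocentre is formed.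

**Step 2**
Reactants: 3 (2E)-4-(diethoxymethyl)penta-2,4-dienal; 4 tert-butyl 3-oxopentanoate
Product: 8 2-[(1R)-4-methyl-5-oxocyclohex-3-en-1-yl]prop-2-enal, via Michael adduct 5 (not isolated), via keto ester 6 (not isolated), via acetal enone 7 (not isolated)
Conditions: (S)-2-[bis(3,5-bis(trifluoromethyl)phenyl)(trimethylsilyloxy)methyl]pyrrolidine (10 mol%), toluene, 0 °C to rt; then TsOH·H2O (20 mol%), toluene, 80 °C; then 1 M HCl, THF, rt
Reagents that add atoms: water, O
Why: Iminium-ion Michael addition with a diarylprolinol silyl ether (Jørgensen–Hayashi catalysis), in which the ketoester adds 1,4 to the E-iminium of 3 on the face opposite the bulky diaryl(silyloxy)methyl arm and so sets C6 (R in 5–8, the 6S centre of the target), after which acid drives the six-membered aldol condensation of the ethyl-ketone CH2 on the aldehyde, tert-butyl ester cleavage with decarboxylation and hydrolysis of the acetal.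

**Step 3**
Reactants: 9 (3-methylbut-2-en-1-yl)magnesium chloride; 10 2-isopropoxy-4,4,5,5-tetramethyl-1,3,2-dioxaborolane
Product: 11 4,4,5,5-tetramethyl-2-(2-methylbut-3-en-2-yl)-1,3,2-dioxaborolane
Conditions: THF, −78 °C to rt; then HCl in Et2O; distillation
Reagents that add atoms: none
Why: Borylation of an allylic Grignard reagent, which attacks the borate through its γ-carbon to give the tertiary α,α-dimethylallyl boronate; as a pinacol ester this does not undergo 1,3-boron shift, and any primary isomer is removed by distillation; no stereocentre is formed.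

**Step 4**
Reactants: 8 2-[(1R)-4-methyl-5-oxocyclohex-3-en-1-yl]prop-2-enal; 11 4,4,5,5-tetramethyl-2-(2-methylbut-3-en-2-yl)-1,3,2-dioxaborolane
Product: 13 (5R)-5-[(3S)-3-hydroxy-6-methylhepta-1,5-dien-2-yl]-2-methylcyclohex-2-en-1-one, via pinacol borate ester 12 (not isolated)
Conditions: (S)-TRIP [(S)-3,3'-bis(2,4,6-triisopropylphenyl)-1,1'-binaphthyl-2,2'-diyl hydrogen phosphate] (10 mol%), 4 Å MS, toluene, −30 °C; aqueous work-up
Reagents that add atoms: none
Why: Proposed new method: a chiral-phosphoric-acid-catalysed, γ-selective allylboration with a tertiary α,α-dimethylallyl pinacol boronate, in which the acid P–OH hydrogen-bonds to the pseudo-axial boronate oxygen and P=O to the formyl C–H in a closed chair transition state, the unsubstituted CH2 terminus of 11 attacks the Si face of the aldehyde of 8 and the allyl shift forms the C8–C9 bond, the linear prenyl group (no E/Z issue because the new alkene terminus is CMe2) and the 8S carbinol under catalyst control, the ring ketone being inert to allyl pinacol boronates; the closest known reactions are the TRIP-catalysed allyl- and crotylboration of aldehydes with pinacol boronates and the uncatalysed γ-addition of α,α-dimethylallyl boronates to aldehydes.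

**Step 5**
Reactants: 13 (5R)-5-[(3S)-3-hydroxy-6-methylhepta-1,5-dien-2-yl]-2-methylcyclohex-2-en-1-one; 14 angelic acid
Product: 16 (3S)-6-methyl-2-[(1R)-4-methyl-5-oxocyclohex-3-en-1-yl]hepta-1,5-dien-3-yl (2Z)-2-methylbut-2-enoate, via mixed anhydride 15 (not isolated)
Conditions: 14, 2,4,6-Cl3C6H2COCl, Et3N, toluene, rt; then 13, toluene, 75 °C (no DMAP)
Reagents that add atoms: none
Why: Yamaguchi-type esterification in which the alcohol attacks the less hindered angeloyl carbonyl of mixed anhydride 15; leaving out the nucleophilic amine catalyst keeps the Z (angelate) geometry, and C8 is untouched because acylation is on oxygen.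

**Step 6**
Reactants: 16 (3S)-6-methyl-2-[(1R)-4-methyl-5-oxocyclohex-3-en-1-yl]hepta-1,5-dien-3-yl (2Z)-2-methylbut-2-enoate
Product: 17 (3S)-2-[(1R,5R)-5-hydroxy-4-methylcyclohex-3-en-1-yl]-6-methylhepta-1,5-dien-3-yl (2Z)-2-methylbut-2-enoate
Conditions: NaBH4, CeCl3·7H2O, MeOH, −78 °C
Reagents that add atoms: none
Why: Luche 1,2-reduction, in which axial hydride delivery to the cerium-activated enone carbonyl gives the pseudo-equatorial C2 alcohol cis to the C6 side chain (the carvone to cis-carveol selectivity), with the esters and isolated alkenes inert.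

**Step 7**
Reactants: 17 (3S)-2-[(1R,5R)-5-hydroxy-4-methylcyclohex-3-en-1-yl]-6-methylhepta-1,5-dien-3-yl (2Z)-2-methylbut-2-enoate
Product: 18 (3S)-2-[(1S,3S,5R,6R)-5-hydroxy-6-methyl-7-oxabicyclo[4.1.0]heptan-3-yl]-6-methylhepta-1,5-dien-3-yl (2Z)-2-methylbut-2-enoate
Conditions: VO(acac)2 (2 mol%), t-BuOOH, CH2Cl2, 0 °C to rt
Reagents that add atoms: tert-butyl hydroperoxide, CC(C)(C)OO
Why: Hydroxyl-directed vanadium-catalysed epoxidation (Sharpless–Michaelson), in which the vanadate ester of the C2 alcohol delivers oxygen to the same face of the adjacent trisubstituted ring alkene and so sets C3 and C4 with the oxirane cis to the hydroxyl and therefore cis to the C6 side chain, while the prenyl, 1,1-disubstituted and angelate alkenes, which have no free allylic hydroxyl, do not react.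

**Step 8**
Reactants: 18 (3S)-2-[(1S,3S,5R,6R)-5-hydroxy-6-methyl-7-oxabicyclo[4.1.0]heptan-3-yl]-6-methylhepta-1,5-dien-3-yl (2Z)-2-methylbut-2-enoate
Product: 19 (3S)-6-methyl-2-[(1S,3R,6S)-6-methyl-5-oxo-7-oxabicyclo[4.1.0]heptan-3-yl]hepta-1,5-dien-3-yl (2Z)-2-methylbut-2-enoate
Conditions: Dess–Martin periodinane, NaHCO3, CH2Cl2, 0 °C to rt
Reagents that add atoms: none
Why: Dess–Martin oxidation of the secondary epoxy alcohol to the α,β-epoxy ketone under buffered conditions that open neither the oxirane nor isomerise the angelate; no stereocentre changes.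

**Step 9**
Reactants: 19 (3S)-6-methyl-2-[(1S,3R,6S)-6-methyl-5-oxo-7-oxabicyclo[4.1.0]heptan-3-yl]hepta-1,5-dien-3-yl (2Z)-2-methylbut-2-enoate; 20 3-methylbut-2-enoyl chloride
Product: 22 (1S,3S,4S,6S)-1-methyl-4-[(3S)-6-methyl-3-{[(2Z)-2-methylbut-2-enoyl]oxy}hepta-1,5-dien-2-yl]-2-oxo-7-oxabicyclo[4.1.0]heptan-3-yl 3-methylbut-2-enoate, via sodium alkoxide 21 (not isolated)
Conditions: NaN(SiMe3)2, THF, −78 °C; racemic 2-(phenylsulfonyl)-3-phenyloxaziridine, −78 °C; then 20, −78 to 0 °C
Reagents that add atoms: 2-(phenylsulfonyl)-3-phenyloxaziridine, O=S(=O)(N1OC1c1ccccc1)c1ccccc1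
Why: Enolate α-oxygenation with a Davis oxaziridine followed by in-flask O-acylation, in which C1 is the only enolisable α-carbon (C3 is quaternary) and the oxaziridine attacks the sodium enolate anti to the adjacent C6 side chain to give the 1,6-trans alkoxide (also the thermodynamic diequatorial epimer), which the acid chloride traps at low temperature.

**Compound list**
1 | 2-bromo-3,3-diethoxyprop-1-ene | C=C(Br)C(OCC)OCC | starting material
2 | acrolein (prop-2-enal) | C=CC=O | starting material
3 | (2E)-4-(diethoxymethyl)penta-2,4-dienal | O=C/C=C/C(=C)C(OCC)OCC | intermediate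
4 | tert-butyl 3-oxopentanoate | CCC(=O)CC(=O)OC(C)(C)C | starting material
5 | tert-butyl (3R)-4-(diethoxymethyl)-3-(2-oxoethyl)-2-propanoylpent-4-enoate (C2 epimers) | C=C(C(OCC)OCC)[C@@H](C(C(=O)CC)C(=O)OC(C)(C)C)CC=O | intermediate
6 | tert-butyl (6R)-6-(3,3-diethoxyprop-1-en-2-yl)-3-methyl-2-oxocyclohex-3-ene-1-carboxylate (C1 epimers) | C=C(C(OCC)OCC)[C@@H]1CC=C(C)C(=O)C1C(=O)OC(C)(C)C | intermediate
7 | (5R)-5-(3,3-diethoxyprop-1-en-2-yl)-2-methylcyclohex-2-en-1-one | C=C(C(OCC)OCC)[C@@H]1CC=C(C)C(=O)C1 | intermediate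
8 | 2-[(1R)-4-methyl-5-oxocyclohex-3-en-1-yl]prop-2-enal | C=C(C=O)[C@@H]1CC=C(C)C(=O)C1 | intermediate
9 | (3-methylbut-2-en-1-yl)magnesium chloride | CC(C)=CC[Mg]Cl | starting material
10 | 2-isopropoxy-4,4,5,5-tetramethyl-1,3,2-dioxaborolane | CC(C)OB1OC(C)(C)C(C)(C)O1 | starting material
11 | 4,4,5,5-tetramethyl-2-(2-methylbut-3-en-2-yl)-1,3,2-dioxaborolane | C=CC(C)(C)B1OC(C)(C)C(C)(C)O1 | intermediate
12 | 2-({(3S)-6-methyl-2-[(1R)-4-methyl-5-oxocyclohex-3-en-1-yl]hepta-1,5-dien-3-yl}oxy)-4,4,5,5-tetramethyl-1,3,2-dioxaborolane | C=C([C@H](CC=C(C)C)OB2OC(C)(C)C(C)(C)O2)[C@@H]1CC=C(C)C(=O)C1 | intermediate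
13 | (5R)-5-[(3S)-3-hydroxy-6-methylhepta-1,5-dien-2-yl]-2-methylcyclohex-2-en-1-one | C=C([C@H](CC=C(C)C)O)[C@@H]1CC=C(C)C(=O)C1 | intermediate
14 | angelic acid, (2Z)-2-methylbut-2-enoic acid | C/C=C(/C)C(=O)O | starting material
15 | (2Z)-2-methylbut-2-enoic 2,4,6-trichlorobenzoic anhydride | C/C=C(/C)C(=O)OC(=O)c1c(Cl)cc(Cl)cc1Cl | intermediate
16 | (3S)-6-methyl-2-[(1R)-4-methyl-5-oxocyclohex-3-en-1-yl]hepta-1,5-dien-3-yl (2Z)-2-methylbut-2-enoate | C=C([C@H](CC=C(C)C)OC(=O)/C(C)=C\C)[C@@H]1CC=C(C)C(=O)C1 | intermediate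
17 | (3S)-2-[(1R,5R)-5-hydroxy-4-methylcyclohex-3-en-1-yl]-6-methylhepta-1,5-dien-3-yl (2Z)-2-methylbut-2-enoate (hydroxyl cis to the side chain) | C=C([C@H](CC=C(C)C)OC(=O)/C(C)=C\C)[C@@H]1CC=C(C)[C@H](O)C1 | intermediate
18 | (3S)-2-[(1S,3S,5R,6R)-5-hydroxy-6-methyl-7-oxabicyclo[4.1.0]heptan-3-yl]-6-methylhepta-1,5-dien-3-yl (2Z)-2-methylbut-2-enoate (oxirane, hydroxyl and side chain all cis) | C=C([C@H](CC=C(C)C)OC(=O)/C(C)=C\C)[C@@H]1C[C@@H]2O[C@]2(C)[C@H](O)C1 | intermediate
19 | (3S)-6-methyl-2-[(1S,3R,6S)-6-methyl-5-oxo-7-oxabicyclo[4.1.0]heptan-3-yl]hepta-1,5-dien-3-yl (2Z)-2-methylbut-2-enoate (oxirane cis to the side chain) | C=C([C@H](CC=C(C)C)OC(=O)/C(C)=C\C)[C@@H]1C[C@@H]2O[C@]2(C)C(=O)C1 | intermediate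
20 | 3-methylbut-2-enoyl chloride (senecioyl chloride) | CC(C)=CC(=O)Cl | starting material
21 | sodium (1S,3S,4S,6S)-1-methyl-4-[(3S)-6-methyl-3-{[(2Z)-2-methylbut-2-enoyl]oxy}hepta-1,5-dien-2-yl]-2-oxo-7-oxabicyclo[4.1.0]heptan-3-olate | C=C([C@H](CC=C(C)C)OC(=O)/C(C)=C\C)[C@@H]1C[C@@H]2O[C@]2(C)C(=O)[C@H]1[O-].[Na+] | intermediate
22 | (1S,3S,4S,6S)-1-methyl-4-[(3S)-6-methyl-3-{[(2Z)-2-methylbut-2-enoyl]oxy}hepta-1,5-dien-2-yl]-2-oxo-7-oxabicyclo[4.1.0]heptan-3-yl 3-methylbut-2-enoate | C=C([C@H](CC=C(C)C)OC(=O)/C(C)=C\C)[C@@H]1C[C@@H]2O[C@]2(C)C(=O)[C@H]1OC(=O)C=C(C)C | target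

**Step count and risks**
Total steps: 9. Longest linear sequence: 8 (steps 1, 2, 4, 5, 6, 7, 8, 9); step 3 is a one-step side branch.

Most likely to fail:

Step 2. Dienal 3 has an unhindered δ-CH2 and a branched γ-carbon, so 1,6-addition may compete with the wanted 1,4-addition, and the allylic acetal and 2-substituted acrolein must survive hot acid. The fallback removes the diene from the Michael step. It sets out from 4. Cross-metathesis of 4,4-diethoxybut-1-ene with crotonaldehyde (second-generation Grubbs catalyst) gives (2E)-5,5-diethoxypent-2-enal F1. The same amine-catalysed Michael addition, aldol condensation and decarboxylation with 4 gives (5S)-5-(2,2-diethoxyethyl)-2-methylcyclohex-2-en-1-one F2. Aqueous acid unmasks [(1S)-4-methyl-5-oxocyclohex-3-en-1-yl]acetaldehyde F3. Amine-catalysed α-methylenation of F3 with aqueous formaldehyde (pyrrolidine, propionic acid, isopropanol, 45 °C) rejoins the route at 8.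

Step 4 (the new step). The gem-dimethyl group next to boron may slow the catalysed pathway or erode facial control. The fallback uses known chemistry and sets out from 8. The established (S)-TRIP-catalysed allylboration with commercial allyl pinacolboronate gives (5R)-5-[(3S)-3-hydroxyhexa-1,5-dien-2-yl]-2-methylcyclohex-2-en-1-one F4. Only its monosubstituted alkene undergoes cross-metathesis with 2-methylbut-2-ene (second-generation Grubbs catalyst), which installs the prenyl terminus and rejoins the route at 13.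

Step 9. The free α-alkoxide 21 sits next to a ketone and an oxirane, so α-ketol shift, epoxide migration or addition to the sulfonimine by-product may occur before acylation. The fallback forms the C1–O bond with the acyl group already attached and sets out from 19. Senecioyl chloride 20 with aqueous H2O2 and NaOH at 0 °C gives bis(3-methylbut-2-enoyl) peroxide F5. The sodium enolate of 19 (NaN(SiMe3)2, THF, −78 °C) attacks the peroxide O–O bond of F5 anti to the C6 side chain and gives 22 directly, with no free alkoxide formed.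

**Further compounds**
F1 | step 2 | (2E)-5,5-diethoxypent-2-enal | CCOC(C/C=C/C=O)OCC
F2 | step 2 | (5S)-5-(2,2-diethoxyethyl)-2-methylcyclohex-2-en-1-one | CCOC(C[C@@H]1CC=C(C)C(=O)C1)OCC
F3 | step 2 | [(1S)-4-methyl-5-oxocyclohex-3-en-1-yl]acetaldehyde | O=CC[C@@H]1CC=C(C)C(=O)C1
F4 | step 4 | (5R)-5-[(3S)-3-hydroxyhexa-1,5-dien-2-yl]-2-methylcyclohex-2-en-1-one | C=C([C@H](CC=C)O)[C@@H]1CC=C(C)C(=O)C1
F5 | step 9 | bis(3-methylbut-2-enoyl) peroxide | CC(C)=CC(=O)OOC(=O)C=C(C)C
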